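Set the flasks side by side and follow each unit of partner.

common to all: starting material 0.59 M; partner 0.472 M; time 80 s

| charge | temperature |
|---|---|
| spring | 15 °C |
| noon | 45 °C |
| dusk | 30 °C |
| autumn | 0 °C |

    starting material + partner → first product (k1 = 0.0269 M⁻¹ s⁻¹, Ea1 = 47.0 kJ mol⁻¹)
    partner + first product → double product (k2 = 0.00632 M⁻¹ s⁻¹, Ea2 = 45.0 kJ mol⁻¹)
    partner + double product → tris adduct (k3 = 0.0133 M⁻¹ s⁻¹, Ea3 = 40.0 kJ mol⁻¹)
    partner + tris adduct ⇌ tetra adduct (K4 = 2.9 M⁻¹, k4 = 0.0265 M⁻¹ s⁻¹, Ea4 = 60.0 kJ mol⁻¹, ΔH4 = −1.00 kJ mol⁻¹)
    starting material + first product → side product (k5 = 0.00126 M⁻¹ s⁻¹, Ea5 = 56.0 kJ mol⁻¹)
    partner → decomposed reagent (k6 = 0.0101 s⁻¹, Ea6 = 69.0 kJ mol⁻¹)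
    (constants at 0 °C)

- percent here means starting material units held: one side product counts as two
- constants are those at 0 °C; use the activation energies and enthalpies for any other temperature

1. the flask that comes out highest in amount of first product, in percent of the starting material charged, or "all alike" when all lie within 1.5 percentage points (spring / noon / dusk / autumn / all alike)
2. first product at the end, in percent of the starting material charged, spring
3. first product at the end, in percent of the starting material charged, noon
4. first product at the end, in percent of the starting material charged, dusk
5. first product at the end, in percent of the starting material charged, autumn

At the start of autumn, 1.57 units of partner enter the step to first product for each unit that decomposes. This ratio, the rate constant of that step times [starting material] over the decomposition constant, is the partner's split, a selectivity factor. Here is the puzzle: from autumn to noon the step to first product speeds up 19 times, yet the split sinks to 0.399. It clears when I scale by activation energy: over the same two temperatures, decomposition speeds up 73.5 times, a bigger factor than the step to first product gets.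

Now I solve noon at both ends. At the early end, the partner lasts 0.963 s on average, which is shorter than the 80 s of the flask. So the split sets what is made: 22.8 % of the starting material charged, a slight overestimate since [starting material] falls meanwhile. At the late end, the steps that need partner have stopped, and first product is lost to side product at 0.0188 s⁻¹, with [starting material] held at what the early end leaves. Joining the two ends, noon holds 5.09 %.

Autumn joins less cleanly, because its partner lasts 38.5 s, which is not much shorter than the time. Holding the split at its starting value, I get 40.3 %, on the high side since the split falls with [starting material]. I commit to autumn as highest, well above noon.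

The forecast also names autumn, with 28.5 % for spring, 5.4 % for noon, 17 % for dusk and 33.5 % for autumn. That puts it below my autumn figure and just above my noon figure. Its ground is that “hot flasks lose partner before it can react”.

The simulation gives 28.6 % for spring, 5.30 % for noon, 16.6 % for dusk and 33.3 % for autumn, so autumn is highest. At noon, partner stands at 0 % and decomposed reagent at 0.346 M, which is 73.3 % of the partner charge. The noon answer has moved 5 points with starting material at 0.344 M or 1.59 M, and with partner raised to 0.758 M. In autumn the split at the asked time reads 0.99, with 62.7 % of starting material left, and the neighbour of autumn charged with 1.2 M of partner starts from the same split, which by 80.0 s has sunk to 0.447, with first product at 58.3 %.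

(The rate constants are those of an exercise.)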